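What does this flask hold at 40 min, and which option brings more target out of it?

all flasks: solid substrate 0.20 M; gas 9.6 mM (held)

| flask | temperature | remark | time |
|---|---|---|---|
| epsilon | 20 °C | the very flask that is asked about, followed so far |  |
| beta | 5 °C | run made earlier |  |
| flask | 20 °C |  | 40 min |

| run | time / min | target / % |
|---|---|---|
| epsilon | 2.50 | 37.0 |
| epsilon | 5.00 | 48.3 |
| epsilon | 10.0 | 31.5 |
| epsilon | 15.0 | 29.6 |
| epsilon | 30.0 | 28.8 |
| beta | 5.00 | 45.2 |
| beta | 10.0 | 67.6 |
| beta | 20.0 | 50.4 |
| beta | 30.0 | 36.9 |
| beta | 60.0 | 14.2 |

(readings scatter by 1 percentage point)

- target, in percent of the solid substrate first charged, at 40 min
- the option that brings most further target ("none" if no option brings more than 2 percentage points) (south / west / south-east / none)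
- target present, with what was taken out counted in, in percent of the solid substrate first charged, after south
- target present, with what was taken out counted in, in percent of the solid substrate first charged, after west

- south: change nothing and wait 80 min more
- west: at 40 min raise the temperature by 15 K, then wait 80 min
- south-east: at 40 min take out 90% of the target then present, then wait 80 min

- solid, in amounts per volume of the solution: solid substrate
- target taken out counts as made
- at the start none of the solid substrate is in solution
- at the start none of the gas is in solution

In the epsilon run, which is this very flask so far, the target rises, falls and stands near 28.8% at 30.0 min, so I take that reading as my estimate for 40 min and expect south to add nothing. My objection is that a standstill may be a slow fall, so I count half-lives: the excess over that reading drops from 19 percentage points at 5.00 min to 2.7 points at 10.0 min, which reads as a relaxation half-life of about 1.75 min, and 40 min is 22.9 of those.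

I read the level as a reversible step and name the plateau ratio: the share of the charge that is not target, over the target share, once many relaxation half-lives have passed, which is the equilibrium constant of that step, here read from the epsilon run as about 2.47. The beta run objects, since at 5 °C it falls to 14.2% at 60.0 min without levelling. But its ratio, read the same way, has then already reached 6.04, so I take the plateau ratio to shrink on warming, by a factor that I read as 2.45 or more over the step between the runs. West's rise of 15 K is a step of that size, so dividing once more gives about 1.01 and a target of 49.7%. The same rise may count a little less higher up, but the beta run was still falling, which pushes the other way. South-east lets the remainder return to the same ratio and gains 18 points, less than west's 21 points, so I commit to west, as a judgement.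

The forecast gives 28.6% now, 28.3% after south, 28% after west and none as best, reading the plateau as “the agent driving the reaction, probably a catalyst, dying quickly”. On now and south my reckoning stands close to it; on west we part.

The flask gives 29.4%, and south adds 0 points, south-east 19 points and west 30 points, so west is best, at 58.9%. At 40.0 min the isomer of the product holds 70.5% of the charge in this flask.

    solid substrate ⇌ dissolved substrate, rate k1*(cs1 - [dissolved substrate]) while solid is left; crystals form when [dissolved substrate] > cs1 (solubility = 0.0930 M, k = 0.350 /s)
    dissolved substrate + reagent → target (k = 1.50 /M/s, Ea = 49.0 kJ/mol)
    2 solid substrate → self-condensation product (k = 1.60 × 10⁻⁴ /M/s, Ea = 65.0 kJ/mol)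
    gas ⇌ reagent, rate k4*(csat - [reagent]) (kL = 0.160 /s)
    target ⇌ isomer of the product (K = 2.40, k = 0.00540 /s, Ea = 84.0 kJ/mol, ΔH = −62.0 kJ/mol)
    (constants at 20 °C)

In this flask after west, what is not target stands to target as 0.698, below the plateau ratio of 2.47 read at 20 °C. The neighbour at −5 °C, colder than the beta run, stands at no plateau ratio at 40.0 min: it holds 30.8% isomer of the product to 68.2% target, a ratio of 0.452, below the 6.04 read in the beta run at 60.0 min.

The runs stem from a simulated flask with constants of no real substance; scatter was added.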